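**Strategy.** The route rests on cutting the saturated C5–C22 tether at C9–C10, a bond between two primary, unbranched carbons: C9 is the fifth chain carbon beyond the C3=C4 alkene and C10 the thirteenth from the para-hydroxyphenyl ring. A copper-catalysed sp3–sp3 coupling of a C13 arylalkyl Grignard reagent with a primary bromide forms it and delivers the whole skeleton in one operation. The electrophile is the complete C1–C9 head, (2R,3E)-9-bromo-2,4-dimethylnon-3-enoic acid, used as its magnesium carboxylate, which masks C1 and shields the C2 stereocentre from enolisation. C2 is set earlier by auxiliary-controlled methylation of an (E)-β,γ-unsaturated imide whose alkene geometry comes from alkyne carboalumination.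

Key step: step 8

Remark: the phenol is carried as a triisopropylsilyl ether and freed with fluoride, because acidic deprotection would lactonise the 4-methyl-3-enoic acid; compounds 1, 7, 14 and 16 are taken as commercial.

**Step 1**
Reactants: 1 7-bromohept-1-yne
Product: 4 (3E)-9-bromo-4-methylnon-3-en-1-ol, via (E)-alkenyldimethylalane 2 (not isolated), via lithium alkenyl(butyl)dimethylaluminate 3 (not isolated)
Conditions: Me3Al (2.5 equiv), Cp2ZrCl2 (0.25 equiv), CH2Cl2, 0 °C → rt; volatiles removed in vacuo, hexane; n-BuLi (1 equiv), −78 → 0 °C; ethylene oxide, THF, −78 °C → rt; 1 M HCl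
Reagents that add atoms: trimethylaluminium C[Al](C)C; ethylene oxide C1CO1
Why: Negishi zirconium-catalysed carboalumination adds Me and Al syn across the terminal alkyne (Me to the internal carbon), which fixes the 3E geometry, and the derived alanate opens ethylene oxide with retention at the alkenyl carbon; n-BuLi is taken up by the Lewis-acidic alane in hexane before it can attack the primary bromide.

**Step 2**
Reactants: 4 (3E)-9-bromo-4-methylnon-3-en-1-ol
Product: 6 (3E)-9-bromo-4-methylnon-3-enoic acid, via (E)-9-bromo-4-methylnon-3-enal 5 (not isolated)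
Conditions: TEMPO (0.2 equiv), PhI(OAc)2 (2.2 equiv), MeCN/H2O 1:1, rt
Reagents that add atoms: water O
Why: Oxoammonium (TEMPO/hypervalent iodine) oxidation takes the primary alcohol through the aldehyde hydrate to the acid under near-neutral conditions, which should neither move the β,γ-alkene into conjugation nor lactonise it.

**Step 3**
Reactants: 6 (3E)-9-bromo-4-methylnon-3-enoic acid; 7 (R)-4-benzyloxazolidin-2-one
Product: 9 (4R)-4-benzyl-3-[(3E)-9-bromo-4-methylnon-3-enoyl]oxazolidin-2-one, via mixed pivalic anhydride 8 (not isolated)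
Conditions: PivCl, Et3N, THF, −20 °C; then LiCl, 7, −20 °C → rt
Reagents that add atoms: none
Why: N-acylation of the oxazolidinone through the mixed pivalic anhydride with LiCl activation avoids strong base, so the β,γ-unsaturated acyl group should not isomerise.

**Step 4**
Reactants: 9 (4R)-4-benzyl-3-[(3E)-9-bromo-4-methylnon-3-enoyl]oxazolidin-2-one
Product: 11 (4R)-4-benzyl-3-[(2R,3E)-9-bromo-2,4-dimethylnon-3-enoyl]oxazolidin-2-one, via sodium (Z)-dienolate 10 (not isolated)
Conditions: NaHMDS (1.1 equiv), THF, −78 °C; MeI (5 equiv), −78 → −40 °C; AcOH quench at −78 °C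
Reagents that add atoms: iodomethane CI
Why: Evans asymmetric alkylation: the chelated Z-enolate is methylated at the α-carbon on the face opposite the benzyl group, which gives 2R with the (R)-auxiliary, while the C3=C4 bond keeps its E geometry because it does not rotate in the dienolate at −78 °C.

**Step 5**
Reactants: 11 (4R)-4-benzyl-3-[(2R,3E)-9-bromo-2,4-dimethylnon-3-enoyl]oxazolidin-2-one
Product: 13 (2R,3E)-9-bromo-2,4-dimethylnon-3-enoic acid, via lithium peroxycarboxylate 12 (not isolated)
Conditions: LiOH (2 equiv), 30% H2O2 (4 equiv), THF/H2O 3:1, 0 °C; aq. Na2SO3; 1 M HCl to pH 3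
Reagents that add atoms: hydrogen peroxide OO
Why: Evans auxiliary cleavage: the weakly basic hydroperoxide anion attacks the exocyclic carbonyl selectively and sulfite reduces the peracid, so the allylic C2 stereocentre should survive and the auxiliary is recovered.

**Step 6**
Reactants: 14 4-(2-bromoethyl)phenol
Product: 15 [4-(2-bromoethyl)phenoxy]tri(propan-2-yl)silane
Conditions: TIPSCl (1.1 equiv), imidazole (2 equiv), CH2Cl2, 0 °C → rt
Reagents that add atoms: chlorotri(propan-2-yl)silane CC(C)[Si](Cl)(C(C)C)C(C)C
Why: Imidazole-mediated O-silylation of the phenol; the base is too weak to trigger spirocyclisation of the phenoxide onto the bromoethyl group.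

**Step 7**
Reactants: 15 [4-(2-bromoethyl)phenoxy]tri(propan-2-yl)silane; 16 1,11-dibromoundecane
Product: 18 [4-(13-bromotridecyl)phenoxy]tri(propan-2-yl)silane, via arylethylmagnesium bromide 17 (not isolated)
Conditions: Mg, THF, 45 °C; then added to 16 (4 equiv), Li2CuCl4 (3 mol %), THF, −10 °C → rt
Reagents that add atoms: none
Why: Copper-catalysed Grignard–alkyl bromide coupling (Kochi type) of a primary Grignard reagent with a primary bromide; the excess of the symmetrical dibromide should hold the reaction at mono-substitution and is recovered by distillation.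

**Step 8**
Reactants: 18 [4-(13-bromotridecyl)phenoxy]tri(propan-2-yl)silane; 13 (2R,3E)-9-bromo-2,4-dimethylnon-3-enoic acid
Product: 21 (2R,3E)-2,4-dimethyl-22-{4-[tri(propan-2-yl)silyloxy]phenyl}docos-3-enoic acid, via tridecylmagnesium bromide 19 (not isolated), via chloromagnesium carboxylate 20 (not isolated)
Conditions: 18, Mg, THF, 45 °C (gives 19); separately 13, MeMgCl (1.0 equiv), THF, −20 °C (gives 20); 19 (1.3 equiv) added to 20 and Li2CuCl4 (5 mol %), THF/NMP, −20 → 0 °C; 1 M HCl
Reagents that add atoms: none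
Why: The primary alkylmagnesium 19 transmetalates to copper to give an alkylcuprate(I), which attacks the primary C9–Br carbon of 20 in an SN2-type oxidative addition and releases the C9–C10 bond by reductive elimination from copper(III). The closest known reaction type is the Li2CuCl4-catalysed (Kochi-type) coupling of alkyl Grignard reagents with halomagnesium ω-bromoalkanoates. No ring is closed and no stereocentre is created; C2 and the 3E alkene are carried through unchanged. The step needs substitution at C9 to outrun Grignard homocoupling, attack at the carboxyl carbon and deprotonation at C2. Converting the acid first into carboxylate 20 with one equivalent of MeMgCl makes C1 inert to nucleophiles and puts the C2–H out of reach of a Grignard reagent at −20 °C. Both coupling carbons are primary and unbranched and C9 lies five carbons from the alkene, so neither β-elimination nor allylic SN2′ substitution should compete.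

**Step 9**
Reactants: 21 (2R,3E)-2,4-dimethyl-22-{4-[tri(propan-2-yl)silyloxy]phenyl}docos-3-enoic acid
Product: 22 elenic acid, (2R,3E)-22-(4-hydroxyphenyl)-2,4-dimethyldocos-3-enoic acid
Conditions: TBAF (3 equiv), THF, 0 °C → rt; 1 M HCl to pH 3
Reagents that add atoms: none
Why: Fluoride cleaves the aryl silyl ether while the acid sits as its carboxylate, so C2 cannot enolise and no acid is present to lactonise the 4-methyl-3-enoic acid.

**Compound list**

1 | 7-bromohept-1-yne | C#CCCCCCBr | starting material
2 | [(1E)-7-bromo-2-methylhept-1-en-1-yl]dimethylalumane | C[Al](C)/C=C(\C)CCCCCBr | intermediate (not isolated)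
3 | lithium [(1E)-7-bromo-2-methylhept-1-en-1-yl](butyl)dimethylaluminate | [Li+].CCCC[Al-](C)(C)/C=C(\C)CCCCCBr | intermediate (not isolated)
4 | (3E)-9-bromo-4-methylnon-3-en-1-ol | OCC/C=C(\C)CCCCCBr | intermediate
5 | (3E)-9-bromo-4-methylnon-3-enal | O=CC/C=C(\C)CCCCCBr | intermediate (not isolated)
6 | (3E)-9-bromo-4-methylnon-3-enoic acid | OC(=O)C/C=C(\C)CCCCCBr | intermediate
7 | (R)-4-benzyloxazolidin-2-one | O=C1OC[C@@H](Cc2ccccc2)N1 | starting material
8 | (3E)-9-bromo-4-methylnon-3-enoic pivalic anhydride | CC(C)(C)C(=O)OC(=O)C/C=C(\C)CCCCCBr | intermediate (not isolated)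
9 | (4R)-4-benzyl-3-[(3E)-9-bromo-4-methylnon-3-enoyl]oxazolidin-2-one | O=C1OC[C@@H](Cc2ccccc2)N1C(=O)C/C=C(\C)CCCCCBr | intermediate
10 | sodium (1Z,3E)-dienolate of 9 | [Na+].[O-]/C(=C\C=C(/C)CCCCCBr)N1[C@H](Cc2ccccc2)COC1=O | intermediate (not isolated)
11 | (4R)-4-benzyl-3-[(2R,3E)-9-bromo-2,4-dimethylnon-3-enoyl]oxazolidin-2-one | O=C1OC[C@@H](Cc2ccccc2)N1C(=O)[C@H](C)/C=C(\C)CCCCCBr | intermediate
12 | lithium (2R,3E)-9-bromo-2,4-dimethylnon-3-eneperoxoate | [Li+].[O-]OC(=O)[C@H](C)/C=C(\C)CCCCCBr | intermediate (not isolated)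
13 | (2R,3E)-9-bromo-2,4-dimethylnon-3-enoic acid | OC(=O)[C@H](C)/C=C(\C)CCCCCBr | intermediate
14 | 4-(2-bromoethyl)phenol | Oc1ccc(CCBr)cc1 | starting material
15 | [4-(2-bromoethyl)phenoxy]tri(propan-2-yl)silane | BrCCc1ccc(O[Si](C(C)C)(C(C)C)C(C)C)cc1 | intermediate
16 | 1,11-dibromoundecane | BrCCCCCCCCCCCBr | starting material
17 | {2-[4-(triisopropylsilyloxy)phenyl]ethyl}magnesium bromide | Br[Mg]CCc1ccc(O[Si](C(C)C)(C(C)C)C(C)C)cc1 | intermediate (not isolated)
18 | [4-(13-bromotridecyl)phenoxy]tri(propan-2-yl)silane | BrCCCCCCCCCCCCCc1ccc(O[Si](C(C)C)(C(C)C)C(C)C)cc1 | intermediate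
19 | {13-[4-(triisopropylsilyloxy)phenyl]tridecyl}magnesium bromide | Br[Mg]CCCCCCCCCCCCCc1ccc(O[Si](C(C)C)(C(C)C)C(C)C)cc1 | intermediate (not isolated)
20 | chloromagnesium (2R,3E)-9-bromo-2,4-dimethylnon-3-enoate | Cl[Mg]OC(=O)[C@H](C)/C=C(\C)CCCCCBr | intermediate (not isolated)
21 | (2R,3E)-2,4-dimethyl-22-{4-[tri(propan-2-yl)silyloxy]phenyl}docos-3-enoic acid | C/C(=C\[C@@H](C)C(=O)O)CCCCCCCCCCCCCCCCCCc1ccc(O[Si](C(C)C)(C(C)C)C(C)C)cc1 | intermediate
22 | elenic acid, (2R,3E)-22-(4-hydroxyphenyl)-2,4-dimethyldocos-3-enoic acid | C/C(=C\[C@@H](C)C(=O)O)CCCCCCCCCCCCCCCCCCc1ccc(O)cc1 | target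

**Count.** Total steps: 9. Longest linear sequence: 7 (steps 1–5, 8, 9); the aryl branch (steps 6, 7) joins at step 8.

**Steps most likely to fail**

1. Step 8. The magnesium carboxylate may stay heterogeneous, so that the cuprate is used up by homocoupling, or surplus Grignard reagent may deprotonate C2 and erode the stereocentre. The fallback forms the same C9–C10 bond by a palladium/boron coupling of a neutral ester; it sets out from 18 and 13 and comes back at 22. Bromide 18 is dehydrobrominated with t-BuOK in THF to tri(propan-2-yl)[4-(tridec-12-en-1-yl)phenoxy]silane F1. Acid 13 is esterified with 2-(trimethylsilyl)ethanol (DCC, cat. DMAP, CH2Cl2, 0 °C) to 2-(trimethylsilyl)ethyl (2R,3E)-9-bromo-2,4-dimethylnon-3-enoate F2. Hydroboration of F1 with 9-BBN-H (THF, rt) should give the B-alkyl-9-borabicyclo[3.3.1]nonane F3, which is coupled with F2 under alkyl–alkyl Suzuki–Miyaura conditions (Pd(OAc)2, PCy3, K3PO4·H2O, THF, rt) to 2-(trimethylsilyl)ethyl (2R,3E)-2,4-dimethyl-22-{4-[tri(propan-2-yl)silyloxy]phenyl}docos-3-enoate F4. TBAF in THF then removes the silylethyl ester and the aryl silyl ether together and should give 22.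

2. Step 1. The primary bromide may be attacked by n-BuLi before ate-complex formation is complete, or the alanate may open the epoxide sluggishly, so that protonated alkene accumulates. The fallback replaces the epoxide opening by a cross-coupling that delivers the acid oxidation level directly; it sets out from 1 and comes back at 6, so step 2 is not needed. Carboalumination of 1 as in step 1 gives alane 2, which is quenched with I2 (THF, −30 °C) to (1E)-7-bromo-1-iodo-2-methylhept-1-ene F5. Palladium-catalysed coupling of F5 with commercial (2-ethoxy-2-oxoethyl)zinc bromide (Reformatsky reagent; Pd(PPh3)4, THF/DMPU, 50 °C) should give ethyl (3E)-9-bromo-4-methylnon-3-enoate F6, and LiOH in THF/H2O (0 °C → rt) should give 6.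

3. Step 5. The basic peroxide may epimerise the doubly activated C2 centre or displace the primary bromide. The fallback removes the auxiliary by reduction and re-oxidises; it sets out from 11 and comes back at 13. LiBH4 (THF, 1 equiv MeOH, 0 °C) should give (2R,3E)-9-bromo-2,4-dimethylnon-3-en-1-ol F7. Oxidation under the conditions of step 2 (TEMPO, PhI(OAc)2, MeCN/H2O) should pass through (2R,3E)-9-bromo-2,4-dimethylnon-3-enal F8 (not isolated) to 13.

**Further compounds**

F1 | step 8 | tri(propan-2-yl)[4-(tridec-12-en-1-yl)phenoxy]silane | C=CCCCCCCCCCCCc1ccc(O[Si](C(C)C)(C(C)C)C(C)C)cc1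
F2 | step 8 | 2-(trimethylsilyl)ethyl (2R,3E)-9-bromo-2,4-dimethylnon-3-enoate | C[Si](C)(C)CCOC(=O)[C@H](C)/C=C(\C)CCCCCBr
F3 | step 8 | 9-{13-[4-(triisopropylsilyloxy)phenyl]tridecyl}-9-borabicyclo[3.3.1]nonane | B1(CCCCCCCCCCCCCc2ccc(O[Si](C(C)C)(C(C)C)C(C)C)cc2)C3CCCC1CCC3
F4 | step 8 | 2-(trimethylsilyl)ethyl (2R,3E)-2,4-dimethyl-22-{4-[tri(propan-2-yl)silyloxy]phenyl}docos-3-enoate | C/C(=C\[C@@H](C)C(=O)OCC[Si](C)(C)C)CCCCCCCCCCCCCCCCCCc1ccc(O[Si](C(C)C)(C(C)C)C(C)C)cc1
F5 | step 1 | (1E)-7-bromo-1-iodo-2-methylhept-1-ene | I/C=C(\C)CCCCCBr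
F6 | step 1 | ethyl (3E)-9-bromo-4-methylnon-3-enoate | CCOC(=O)C/C=C(\C)CCCCCBr
F7 | step 5 | (2R,3E)-9-bromo-2,4-dimethylnon-3-en-1-ol | OC[C@H](C)/C=C(\C)CCCCCBr
F8 | step 5 | (2R,3E)-9-bromo-2,4-dimethylnon-3-enal | O=C[C@H](C)/C=C(\C)CCCCCBr
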